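**Plan**

1. Numbering as in the target name: C1H=C2(CHO)–C3H(CH2OH)–C4H(Ar)–C4a…C8a. Ring A is the dimethoxybenzo ring, ring B the dihydro ring, ring C the pendant guaiacyl ring.
2. Retrosynthesis: the C2–CHO/C3–CH2OH pair comes from a fused lactone. The C4–C4a bond (ring B) is cut to the open-chain benzylic alcohol 11; ring A attacks a quinone-methide-type cation at C4, as in the ring closure assumed for 8–8′ cyclolignan biosynthesis. The C3–C4 bond is cut by an Evans aldol and the C1=C2 bond by a Stobbe condensation.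
3. Forward: veratraldehyde + dimethyl succinate → (E)-half-ester → N-acyl oxazolidinone → syn aldol with O-silyl vanillin → acid-promoted closure of ring B → auxiliary removal and lactone → half-reduction to the hydroxy enal → desilylation.
4. Enabling feature: oxygen O4′ of ring C is para to C4 and turns the C4 carbinol into a quinoid cation. C4a of ring A is para to the C7 methoxy group and is held next to C4 by the (E)-C1=C2 bond.
5. Stereochemistry: C3 comes from the Evans syn aldol with (S)-4-benzyl-2-oxazolidinone. C4 is set by 1,2-induction from C3 in the ring closure (aryl trans to the C3 substituent). The aldol carbinol centre is consumed.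

Key step: step 5

Remark on the chemistry: the target is a γ-hydroxy enal and is assumed to exist as the open aldehyde drawn, with its cyclic lactol as the minor ring–chain tautomer, so half-reduction of lactone 15 leads to it.

**Route**

Step 1
Reactants: 1 vanillin (4-hydroxy-3-methoxybenzaldehyde)
Product: 2 4-(tert-butyldimethylsilyloxy)-3-methoxybenzaldehyde
Conditions: TBSCl, imidazole, DMF, rt
Reagents that add atoms: tert-butyldimethylsilyl chloride (TBSCl), CC(C)(C)[Si](C)(C)Cl
Why: Imidazole-promoted O-silylation of the phenol (silyl ether formation) leaves the aldehyde untouched and masks the acidic OH for the boron aldol.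

Step 2
Reactants: 3 veratraldehyde (3,4-dimethoxybenzaldehyde); 4 dimethyl succinate
Product: 6 (E)-4-(3,4-dimethoxyphenyl)-3-(methoxycarbonyl)but-3-enoic acid, via Stobbe lactone 5 (not isolated)
Conditions: NaOMe, MeOH, reflux; then aq. HCl
Reagents that add atoms: none
Why: Stobbe condensation: the succinate enolate adds to the aldehyde, the alkoxide lactonizes to 5, and E1cB ring opening should give the half-ester with the aryl group cis to the CH2CO2H arm ((E)-alkene), the geometry the later ring closure needs.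

Step 3
Reactants: 6 (E)-4-(3,4-dimethoxyphenyl)-3-(methoxycarbonyl)but-3-enoic acid; 7 (S)-4-benzyl-2-oxazolidinone
Product: 9 (S)-4-benzyl-3-[(E)-4-(3,4-dimethoxyphenyl)-3-(methoxycarbonyl)but-3-enoyl]oxazolidin-2-one, via mixed pivalic anhydride 8 (not isolated)
Conditions: PivCl, Et3N, THF, −20 °C; then 7, LiCl, −20 °C to rt
Reagents that add atoms: none
Why: N-acylation of the oxazolidinone through the mixed anhydride (Evans imide formation, LiCl/Et3N variant) activates only the free carboxyl group, the conjugated methyl ester being inert.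

Step 4
Reactants: 9 (S)-4-benzyl-3-[(E)-4-(3,4-dimethoxyphenyl)-3-(methoxycarbonyl)but-3-enoyl]oxazolidin-2-one; 2 4-(tert-butyldimethylsilyloxy)-3-methoxybenzaldehyde
Product: 11 (S)-4-benzyl-3-[(2S,3E)-2-{(S)-[4-(tert-butyldimethylsilyloxy)-3-methoxyphenyl](hydroxy)methyl}-4-(3,4-dimethoxyphenyl)-3-(methoxycarbonyl)but-3-enoyl]oxazolidin-2-one (syn aldol adduct), via dibutylboron dienolate 10 (not isolated)
Conditions: Bu2BOTf, i-Pr2NEt, CH2Cl2, 0 °C; then 2, −78 to 0 °C; H2O2, MeOH, aq. NaH2PO4/Na2HPO4 (pH 7), 0 °C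
Reagents that add atoms: none
Why: Evans syn aldol: soft enolization gives the (Z)-boron dienolate 10, which should react at its α-carbon through a Zimmerman–Traxler chair on the face opposite the benzyl group of the auxiliary, setting the future C3 (S in 11, R in the target) and a syn carbinol that is consumed in step 5.

Step 5
Reactants: 11 syn aldol adduct
Product: 13 methyl (3R,4S)-3-{[(S)-4-benzyl-2-oxooxazolidin-3-yl]carbonyl}-4-[4-(tert-butyldimethylsilyloxy)-3-methoxyphenyl]-6,7-dimethoxy-3,4-dihydronaphthalene-2-carboxylate, via benzylic cation 12 (not isolated)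
Conditions: TFA, CH2Cl2, −20 to 0 °C
Reagents that add atoms: none
Why: TFA ionizes the benzylic C4 alcohol of 11 because the para oxygen O4′ of ring C delocalizes the charge into the quinone-methide-type (O-silylated quinoid) cation 12, which is attacked by the ring A carbon ortho to the alkene and para to a methoxy group (future C4a), followed by proton loss to restore the arene (intramolecular Friedel–Crafts alkylation, a 1,6-addition to a quinone methide). The closest known reaction type is the acid-promoted cyclization of 7′-oxygenated 8–8′ lignan precursors to aryltetralins and 1-aryl-1,2-dihydronaphthalenes, which copies the quinone methide ring closure assumed in cyclolignan biosynthesis. Ring B closes in a 6-exo-trig cation–π mode, the (E)-C1=C2 bond holding ring A cis to the cationic carbon. The new C4 stereocenter is controlled by C3: the arene should add to the planar cation on the face anti to the bulky acyl oxazolidinone, giving the trans, pseudo-diaxial 3,4-arrangement, while the carbinol configuration of 11 is lost on ionization. The step needs attack through C6 and not C2 of the dimethoxyphenyl ring, secured by para-methoxy activation and the hindrance at C2, and it needs ring closure to outrun loss of the C3 proton, secured by the six-membered transition state at low temperature; a C3 epimer would in any case be a separable diastereomer because the auxiliary is still attached.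

Step 6
Reactants: 13 cyclized imide ester
Product: 15 (3aR,4S)-4-[4-(tert-butyldimethylsilyloxy)-3-methoxyphenyl]-6,7-dimethoxy-3a,4-dihydronaphtho[2,3-c]furan-1(3H)-one, via hydroxy ester 14 (not isolated)
Conditions: LiBH4, MeOH (1 equiv), THF, 0 °C; then TsOH·H2O (cat.), CH2Cl2, rt
Reagents that add atoms: none
Why: Reductive cleavage of the N-acyl oxazolidinone with LiBH4 (the conjugated methyl ester reacts much more slowly) frees the auxiliary and the primary alcohol 14, which closes the five-membered lactone on the neighbouring ester under acid catalysis (lactonization) without touching either stereocenter.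

Step 7
Reactants: 15 fused lactone
Product: 17 (3R,4S)-4-[4-(tert-butyldimethylsilyloxy)-3-methoxyphenyl]-3-(hydroxymethyl)-6,7-dimethoxy-3,4-dihydronaphthalene-2-carbaldehyde, via lactol 16 (not isolated)
Conditions: i-Bu2AlH (DIBAL-H), CH2Cl2, −78 °C; then aq. potassium sodium tartrate
Reagents that add atoms: none
Why: Half-reduction of the lactone with i-Bu2AlH at −78 °C should stop at the aluminated lactol 16, which on work-up opens to the aryl-conjugated hydroxy enal (lactone-to-lactol reduction followed by ring–chain tautomerism).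

Step 8
Reactants: 17 silyl-protected hydroxy enal
Product: 18 (3R,4S)-4-(4-hydroxy-3-methoxyphenyl)-3-(hydroxymethyl)-6,7-dimethoxy-3,4-dihydronaphthalene-2-carbaldehyde (target)
Conditions: Bu4NF, AcOH, THF, 0 °C
Reagents that add atoms: none
Why: Fluoride cleavage of the aryl silyl ether, buffered with AcOH so that no free phenoxide is exposed to base or air, should release the phenol without touching the enal or the two stereocenters.

**Compound list**

1 | vanillin (4-hydroxy-3-methoxybenzaldehyde) | COc1cc(C=O)ccc1O | starting material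
2 | 4-(tert-butyldimethylsilyloxy)-3-methoxybenzaldehyde | COc1cc(C=O)ccc1O[Si](C)(C)C(C)(C)C | intermediate
3 | veratraldehyde (3,4-dimethoxybenzaldehyde) | COc1ccc(C=O)cc1OC | starting material
4 | dimethyl succinate | COC(=O)CCC(=O)OC | starting material
5 | methyl 2-(3,4-dimethoxyphenyl)-5-oxotetrahydrofuran-3-carboxylate (Stobbe lactone, racemic) | COC(=O)C1CC(=O)OC1c1ccc(OC)c(OC)c1 | intermediate (not isolated)
6 | (E)-4-(3,4-dimethoxyphenyl)-3-(methoxycarbonyl)but-3-enoic acid | COC(=O)/C(=C/c1ccc(OC)c(OC)c1)CC(=O)O | intermediate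
7 | (S)-4-benzyl-2-oxazolidinone | O=C1N[C@@H](Cc2ccccc2)CO1 | starting material
8 | mixed pivalic anhydride of 6 | COC(=O)/C(=C/c1ccc(OC)c(OC)c1)CC(=O)OC(=O)C(C)(C)C | intermediate (not isolated)
9 | (S)-4-benzyl-3-[(E)-4-(3,4-dimethoxyphenyl)-3-(methoxycarbonyl)but-3-enoyl]oxazolidin-2-one | COC(=O)/C(=C/c1ccc(OC)c(OC)c1)CC(=O)N1[C@@H](Cc2ccccc2)COC1=O | intermediate
10 | dibutylboron (Z)-dienolate of 9 | CCCCB(CCCC)O/C(=C\C(C(=O)OC)=C/c1ccc(OC)c(OC)c1)N1[C@@H](Cc2ccccc2)COC1=O | intermediate (not isolated)
11 | (S)-4-benzyl-3-[(2S,3E)-2-{(S)-[4-(tert-butyldimethylsilyloxy)-3-methoxyphenyl](hydroxy)methyl}-4-(3,4-dimethoxyphenyl)-3-(methoxycarbonyl)but-3-enoyl]oxazolidin-2-one | COC(=O)/C(=C/c1ccc(OC)c(OC)c1)[C@@H]([C@H](O)c1ccc(O[Si](C)(C)C(C)(C)C)c(OC)c1)C(=O)N1[C@@H](Cc2ccccc2)COC1=O | intermediate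
12 | benzylic cation from 11 (O-silylated quinone-methide-type cation) | COC(=O)/C(=C/c1ccc(OC)c(OC)c1)[C@@H]([CH+]c1ccc(O[Si](C)(C)C(C)(C)C)c(OC)c1)C(=O)N1[C@@H](Cc2ccccc2)COC1=O | intermediate (not isolated)
13 | methyl (3R,4S)-3-{[(S)-4-benzyl-2-oxooxazolidin-3-yl]carbonyl}-4-[4-(tert-butyldimethylsilyloxy)-3-methoxyphenyl]-6,7-dimethoxy-3,4-dihydronaphthalene-2-carboxylate | COc1cc([C@H]2c3cc(OC)c(OC)cc3C=C(C(=O)OC)[C@@H]2C(=O)N2[C@@H](Cc3ccccc3)COC2=O)ccc1O[Si](C)(C)C(C)(C)C | intermediate
14 | methyl (3R,4S)-4-[4-(tert-butyldimethylsilyloxy)-3-methoxyphenyl]-3-(hydroxymethyl)-6,7-dimethoxy-3,4-dihydronaphthalene-2-carboxylate | COc1cc([C@H]2c3cc(OC)c(OC)cc3C=C(C(=O)OC)[C@@H]2CO)ccc1O[Si](C)(C)C(C)(C)C | intermediate (not isolated)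
15 | (3aR,4S)-4-[4-(tert-butyldimethylsilyloxy)-3-methoxyphenyl]-6,7-dimethoxy-3a,4-dihydronaphtho[2,3-c]furan-1(3H)-one | COc1cc([C@H]2c3cc(OC)c(OC)cc3C=C3C(=O)OC[C@H]23)ccc1O[Si](C)(C)C(C)(C)C | intermediate
16 | (3aR,4S)-4-[4-(tert-butyldimethylsilyloxy)-3-methoxyphenyl]-6,7-dimethoxy-1,3,3a,4-tetrahydronaphtho[2,3-c]furan-1-ol (lactol, both C1 epimers) | COc1cc([C@H]2c3cc(OC)c(OC)cc3C=C3C(O)OC[C@H]23)ccc1O[Si](C)(C)C(C)(C)C | intermediate (not isolated)
17 | (3R,4S)-4-[4-(tert-butyldimethylsilyloxy)-3-methoxyphenyl]-3-(hydroxymethyl)-6,7-dimethoxy-3,4-dihydronaphthalene-2-carbaldehyde | COc1cc([C@H]2c3cc(OC)c(OC)cc3C=C(C=O)[C@@H]2CO)ccc1O[Si](C)(C)C(C)(C)C | intermediate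
18 | (3R,4S)-4-(4-hydroxy-3-methoxyphenyl)-3-(hydroxymethyl)-6,7-dimethoxy-3,4-dihydronaphthalene-2-carbaldehyde | COc1cc([C@H]2c3cc(OC)c(OC)cc3C=C(C=O)[C@@H]2CO)ccc1O | target

**Count and risks**

Total step count: 8. Longest linear sequence: 7 steps (steps 2 to 8, from veratraldehyde and dimethyl succinate); step 1 is a one-step side branch.

Steps most likely to fail:

1. Step 5 (ring closure). The cation may lose the C3 proton, which is α to the imide carbonyl, faster than the ester-deactivated ring A attacks; this would give the 2,3-dibenzylidene succinate and erode C3. The fallback sets out from 11 and removes the auxiliary before the ring is closed. LiBH4 (MeOH, THF, 0 °C) cleaves the imide and the freed primary alcohol lactonizes onto the methyl ester to give the hydroxy lactone (3E,4R)-4-{(S)-[4-(tert-butyldimethylsilyloxy)-3-methoxyphenyl](hydroxy)methyl}-3-(3,4-dimethoxybenzylidene)dihydrofuran-2(3H)-one F1, in which the future C3 is no longer next to a carbonyl group. BF3·OEt2 (CH2Cl2, −78 to −20 °C) then ionizes the carbinol and closes ring B on the lactone-bridged substrate. The fallback comes back to the route at lactone 15.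

2. Step 4 (aldol). Addition of the cross-conjugated boron dienolate to the electron-rich aldehyde may be slow or reversible, with erosion of facial selectivity or reaction at the benzylic terminus. The fallback sets out from 6 and replaces the aldol by an irreversible enolate alkylation followed by oxidative activation of C4.
   - Acid 6 is coupled through mixed anhydride 8 with (R)-4-benzyl-2-oxazolidinone to give (R)-4-benzyl-3-[(E)-4-(3,4-dimethoxyphenyl)-3-(methoxycarbonyl)but-3-enoyl]oxazolidin-2-one F2.
   - Aldehyde 2 is reduced (NaBH4, MeOH, 0 °C) to [4-(tert-butyldimethylsilyloxy)-3-methoxyphenyl]methanol F3 and converted (PBr3, Et2O, 0 °C) into [4-(bromomethyl)-2-methoxyphenoxy](tert-butyl)dimethylsilane F4.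
   - Alkylation of the sodium enolate of F2 (NaN(SiMe3)2, THF, −78 °C) with F4 is an Evans alkylation; with the (R)-auxiliary it should give the same C3 configuration as the aldol with the (S)-auxiliary, in the alkylated imide (R)-4-benzyl-3-[(2R,3E)-2-[4-(tert-butyldimethylsilyloxy)-3-methoxybenzyl]-4-(3,4-dimethoxyphenyl)-3-(methoxycarbonyl)but-3-enoyl]oxazolidin-2-one F5.
   - DDQ (1 equiv, CH2Cl2/TFA, 0 °C) abstracts hydride from the benzylic CH2 para to the silyloxy group, an oxidative cyclization known for dibenzylbutyrolactone lignans. The resulting cation is of the same type as 12 and closes ring B to methyl (3R,4S)-3-{[(R)-4-benzyl-2-oxooxazolidin-3-yl]carbonyl}-4-[4-(tert-butyldimethylsilyloxy)-3-methoxyphenyl]-6,7-dimethoxy-3,4-dihydronaphthalene-2-carboxylate F6.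
   - LiBH4 then TsOH·H2O, as in step 6, cleave the auxiliary. The fallback comes back to the route at lactone 15.

3. Step 7 (half-reduction). The aluminated lactol may collapse and take up a second hydride, giving over-reduction. The fallback sets out from 15. The lactone is reduced fully with LiAlH4 (THF, 0 °C) to the diol [(1S,2R)-1-[4-(tert-butyldimethylsilyloxy)-3-methoxyphenyl]-6,7-dimethoxy-1,2-dihydronaphthalene-2,3-diyl]dimethanol F7. MnO2 (CH2Cl2, rt) then oxidizes only the allylic, styrene-conjugated primary alcohol to the enal. The fallback comes back to the route at 17.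

**Further compounds**

F1 | step 5 | (3E,4R)-4-{(S)-[4-(tert-butyldimethylsilyloxy)-3-methoxyphenyl](hydroxy)methyl}-3-(3,4-dimethoxybenzylidene)dihydrofuran-2(3H)-one | COc1ccc(/C=C2/C(=O)OC[C@@H]2[C@H](O)c2ccc(O[Si](C)(C)C(C)(C)C)c(OC)c2)cc1OC
F2 | step 4 | (R)-4-benzyl-3-[(E)-4-(3,4-dimethoxyphenyl)-3-(methoxycarbonyl)but-3-enoyl]oxazolidin-2-one | COC(=O)/C(=C/c1ccc(OC)c(OC)c1)CC(=O)N1[C@H](Cc2ccccc2)COC1=O
F3 | step 4 | [4-(tert-butyldimethylsilyloxy)-3-methoxyphenyl]methanol | COc1cc(CO)ccc1O[Si](C)(C)C(C)(C)C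
F4 | step 4 | [4-(bromomethyl)-2-methoxyphenoxy](tert-butyl)dimethylsilane | COc1cc(CBr)ccc1O[Si](C)(C)C(C)(C)C
F5 | step 4 | (R)-4-benzyl-3-[(2R,3E)-2-[4-(tert-butyldimethylsilyloxy)-3-methoxybenzyl]-4-(3,4-dimethoxyphenyl)-3-(methoxycarbonyl)but-3-enoyl]oxazolidin-2-one | COC(=O)/C(=C/c1ccc(OC)c(OC)c1)[C@@H](Cc1ccc(O[Si](C)(C)C(C)(C)C)c(OC)c1)C(=O)N1[C@H](Cc2ccccc2)COC1=O
F6 | step 4 | methyl (3R,4S)-3-{[(R)-4-benzyl-2-oxooxazolidin-3-yl]carbonyl}-4-[4-(tert-butyldimethylsilyloxy)-3-methoxyphenyl]-6,7-dimethoxy-3,4-dihydronaphthalene-2-carboxylate | COc1cc([C@H]2c3cc(OC)c(OC)cc3C=C(C(=O)OC)[C@@H]2C(=O)N2[C@H](Cc3ccccc3)COC2=O)ccc1O[Si](C)(C)C(C)(C)C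
F7 | step 7 | [(1S,2R)-1-[4-(tert-butyldimethylsilyloxy)-3-methoxyphenyl]-6,7-dimethoxy-1,2-dihydronaphthalene-2,3-diyl]dimethanol | COc1cc([C@H]2c3cc(OC)c(OC)cc3C=C(CO)[C@@H]2CO)ccc1O[Si](C)(C)C(C)(C)C
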